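Everything rests on cutting ring C at C4a–C4 and O1–C2. This divides the flavonol into 2,4-diprenylphloroglucinol (ring A) and an aroylacetate that supplies C4, C3 with its oxygen, C2 and ring B. The plan exploits the symmetry of ring A: because C6 and C8 bear identical prenyl groups, the one unsubstituted carbon (future C4a) sits between two mirror-related hydroxyls (future O1 and 5-OH), so only one chromone can arise. A single acid-free thermal operation acylates C4a via an aroylketene and closes the pyranone with loss of water. The ester partner, ethyl 2-benzoyloxy-3-(4-benzoyloxyphenyl)-3-oxopropanoate, carries base-labile benzoates that a final methanolysis removes.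

Key step: step 8

Remark on the chemistry: prenyl means 3-methylbut-2-en-1-yl; the target has no stereocentre and no E/Z element, the only stereocentres on the way are racemic, labile and erased when ring C aromatises, and free 2,4-diprenylphloroglucinol is assumed to be air- and acid-sensitive, so it is prepared under argon and used at once.

Step 1
Reactants: 1 phloroglucinol
Product: 2 1,3,5-tris(methoxymethoxy)benzene
Conditions: NaH (3.6 equiv), MOMCl (3.6 equiv), DMF, 0 °C → rt
Reagents that add atoms: chloromethyl methyl ether (MOMCl), COCCl
Why: Williamson-type O-alkylation of the sodium phenoxide by the hard, oxocarbenium-like chloromethyl ether takes place on oxygen and installs three acetal groups that later direct the metalations.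

Step 2
Reactants: 2 1,3,5-tris(methoxymethoxy)benzene; 3 prenyl bromide
Product: 5 1,3,5-tris(methoxymethoxy)-2-prenylbenzene, via aryllithium 4 (not isolated)
Conditions: n-BuLi (1.1 equiv), THF, 0 °C, 1 h; then 3 (1.2 equiv), −78 °C → rt
Reagents that add atoms: none
Why: Directed ortho-metalation followed by SN2 alkylation: every ring C–H of 2 lies between two coordinating OMOM groups, so n-BuLi gives a single aryllithium, which attacks the unhindered primary terminus of the allylic bromide.

Step 3
Reactants: 5 1,3,5-tris(methoxymethoxy)-2-prenylbenzene; 3 prenyl bromide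
Product: 7 1,3,5-tris(methoxymethoxy)-2,4-diprenylbenzene, via aryllithium 6 (not isolated)
Conditions: n-BuLi (1.2 equiv), THF, −20 → 0 °C, 1 h; then 3 (1.3 equiv), −78 °C → rt
Reagents that add atoms: none
Why: A second directed ortho-metalation and SN2 alkylation: the two remaining ring C–H are equivalent and each is still flanked by two OMOM groups, so chelation-assisted ring lithiation should outrun deprotonation of the prenyl CH2 and only one diprenyl isomer is possible.

Step 4
Reactants: 7 1,3,5-tris(methoxymethoxy)-2,4-diprenylbenzene
Product: 9 2,4-diprenylphloroglucinol, via tris(trimethylsilyl) ether 8 (not isolated)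
Conditions: Me3SiOTf (6 equiv), 2,2'-bipyridyl (9 equiv), MeCN, 0 °C → rt, Ar; then MeOH, rt
Reagents that add atoms: none
Why: Silyl triflate/2,2'-bipyridyl cleavage of aryl MOM ethers: under amine-buffered conditions free of Brønsted acid each acetal is exchanged for a trimethylsilyl ether while its CH2OMe unit is passed to the bipyridyl nitrogen, and the methanol quench desilylates the phenols and turns that unit into inert dimethoxymethane, so neither acid (chroman closure) nor free formaldehyde (attack on the open ring carbon) meets the product.

Step 5
Reactants: 10 4-hydroxyacetophenone; 11 diethyl carbonate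
Product: 12 ethyl 3-(4-hydroxyphenyl)-3-oxopropanoate
Conditions: NaH (3.5 equiv), 11 (3 equiv), THF, reflux; then cold 1 M HCl
Reagents that add atoms: none
Why: Crossed Claisen condensation (C-carbethoxylation): excess NaH forms the phenoxide and then the methyl ketone enolate, which is acylated by the non-enolisable carbonate, and deprotonation of the resulting β-keto ester pulls the equilibrium to the product.

Step 6
Reactants: 12 ethyl 3-(4-hydroxyphenyl)-3-oxopropanoate
Product: 13 ethyl 3-(4-benzoyloxyphenyl)-3-oxopropanoate
Conditions: BzCl (1.05 equiv), pyridine (1.5 equiv), CH2Cl2, 0 °C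
Reagents that add atoms: benzoyl chloride, O=C(Cl)c1ccccc1
Why: Chemoselective O-acylation (Einhorn-type benzoylation): the acidic 4-acylphenol reacts with the acylpyridinium species whereas pyridine is too weak to enolise the β-keto ester for acylation, and the new ester also deactivates ring B towards the bromination that follows.

Step 7
Reactants: 13 ethyl 3-(4-benzoyloxyphenyl)-3-oxopropanoate
Product: 15 ethyl 2-benzoyloxy-3-(4-benzoyloxyphenyl)-3-oxopropanoate (racemic), via α-bromo keto ester 14 (not isolated)
Conditions: NBS (1.0 equiv), TsOH·H2O (5 mol %), MeCN, rt; then PhCO2Na (1.5 equiv), DMF, rt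
Reagents that add atoms: sodium benzoate, [Na+].[O-]C(=O)c1ccccc1
Why: Electrophilic α-bromination of the enol by NBS followed by SN2 displacement of the doubly activated secondary bromide by the weakly basic benzoate, the standard entry to 2-acyloxy-β-keto esters; the new centre is racemic, epimerisable and is erased in step 8.

Step 8
Reactants: 9 2,4-diprenylphloroglucinol; 15 ethyl 2-benzoyloxy-3-(4-benzoyloxyphenyl)-3-oxopropanoate
Product: 19 3,4'-di-O-benzoyl-6,8-diprenylkaempferol, via aroylketene 16 (not isolated), via C-acyl diketone 17 (not isolated), via hemiketal 18 (not isolated)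
Conditions: 15 (1.5 equiv, added in portions), degassed Ph2O, 210 °C, slow Ar stream carrying off EtOH and H2O; no acid, no base
Reagents that add atoms: none
Why: Mentzer-type thermal pyrone condensation: the enol of 15 expels ethanol through a six-membered transition state to give aroylketene 16, whose ketene carbon (future C4) is attacked by the only unsubstituted carbon of 9 (future C4a), either directly or after reversible O-acylation and re-ionisation of the aryl ester, giving the 2-acyloxy-1,3-diketone 17, the same kind of intermediate that cyclises in the Allan–Robinson flavonol synthesis. Ring C then closes by 6-exo-trig addition of a flanking phenolic oxygen (future O1) to the aryl ketone carbon (C2) to give hemiketal 18, and irreversible loss of water delivers the aromatic pyranone 19. The closest known reaction is the neat or Ph2O condensation of phloroglucinol with ethyl aroylacetates and with 2-substituted β-keto esters, which gives 5,7-dihydroxyflavones and 3-substituted chromones. No stereocentre survives, because the labile C3 centre of 15 and the two transient centres of 18 all become sp2. Site selectivity is secured by the substrate, since C4a is the single free ring carbon and its two neighbouring hydroxyls are related by the mirror plane of 9, so either closure gives the same 6,8-diprenyl product, while chromone-over-coumarin selectivity follows from the absence of acid (no Pechmann attack at the hindered aryl ketone) and from the much higher electrophilicity of the ketene carbon. Oxygen-free and acid-free heating in the range of aromatic Claisen rearrangements should keep the ortho-prenylphenol units from closing to chromans, the gas stream removes ethanol and water so that 15 is not hydrolysed and decarboxylated, and benzoyl migration to ring A oxygens is harmless because step 9 removes every benzoate.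

Step 9
Reactants: 19 3,4'-di-O-benzoyl-6,8-diprenylkaempferol
Product: 20 6,8-diprenylkaempferol
Conditions: K2CO3 (4 equiv), degassed MeOH–THF, Ar, 0 °C → rt; then AcOH to pH 6
Reagents that add atoms: none
Why: Carbonate-mediated transesterification with methanol cleaves the enol benzoate at O3, the aryl benzoate at O4' and any benzoate that wandered to ring A, leaves prenyl groups and the pyranone untouched, and is run without oxygen because flavonolate anions autoxidise, with a weak-acid quench so that no strong acid meets the ortho-prenylphenols.

Compound list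
1 | phloroglucinol | Oc1cc(O)cc(O)c1 | starting material
2 | 1,3,5-tris(methoxymethoxy)benzene | COCOc1cc(OCOC)cc(OCOC)c1 | intermediate
3 | prenyl bromide (1-bromo-3-methylbut-2-ene) | CC(C)=CCBr | starting material
4 | 2,4,6-tris(methoxymethoxy)phenyllithium | [Li]c1c(OCOC)cc(OCOC)cc1OCOC | intermediate
5 | 1,3,5-tris(methoxymethoxy)-2-prenylbenzene | COCOc1cc(OCOC)c(CC=C(C)C)c(OCOC)c1 | intermediate
6 | 2,4,6-tris(methoxymethoxy)-3-prenylphenyllithium | [Li]c1c(OCOC)cc(OCOC)c(CC=C(C)C)c1OCOC | intermediate
7 | 1,3,5-tris(methoxymethoxy)-2,4-diprenylbenzene | COCOc1cc(OCOC)c(CC=C(C)C)c(OCOC)c1CC=C(C)C | intermediate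
8 | 1,3,5-tris(trimethylsilyloxy)-2,4-diprenylbenzene | C[Si](C)(C)Oc1cc(O[Si](C)(C)C)c(CC=C(C)C)c(O[Si](C)(C)C)c1CC=C(C)C | intermediate
9 | 2,4-diprenylphloroglucinol | Oc1cc(O)c(CC=C(C)C)c(O)c1CC=C(C)C | intermediate
10 | 4-hydroxyacetophenone | CC(=O)c1ccc(O)cc1 | starting material
11 | diethyl carbonate | CCOC(=O)OCC | starting material
12 | ethyl 3-(4-hydroxyphenyl)-3-oxopropanoate | CCOC(=O)CC(=O)c1ccc(O)cc1 | intermediate
13 | ethyl 3-(4-benzoyloxyphenyl)-3-oxopropanoate | CCOC(=O)CC(=O)c1ccc(OC(=O)c2ccccc2)cc1 | intermediate
14 | ethyl 2-bromo-3-(4-benzoyloxyphenyl)-3-oxopropanoate (racemic) | CCOC(=O)C(Br)C(=O)c1ccc(OC(=O)c2ccccc2)cc1 | intermediate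
15 | ethyl 2-benzoyloxy-3-(4-benzoyloxyphenyl)-3-oxopropanoate (racemic, configurationally labile) | CCOC(=O)C(OC(=O)c1ccccc1)C(=O)c1ccc(OC(=O)c2ccccc2)cc1 | intermediate
16 | benzoyloxy(4-benzoyloxybenzoyl)ketene | O=C=C(OC(=O)c1ccccc1)C(=O)c1ccc(OC(=O)c2ccccc2)cc1 | intermediate
17 | 2-benzoyloxy-3-(4-benzoyloxyphenyl)-1-(2,4,6-trihydroxy-3,5-diprenylphenyl)propane-1,3-dione (racemic, labile) | O=C(c1c(O)c(CC=C(C)C)c(O)c(CC=C(C)C)c1O)C(OC(=O)c1ccccc1)C(=O)c1ccc(OC(=O)c2ccccc2)cc1 | intermediate
18 | 3-benzoyloxy-2-(4-benzoyloxyphenyl)-2,5,7-trihydroxy-6,8-diprenylchroman-4-one (transient mixture of diastereomers) | OC1(c2ccc(OC(=O)c3ccccc3)cc2)Oc2c(CC=C(C)C)c(O)c(CC=C(C)C)c(O)c2C(=O)C1OC(=O)c1ccccc1 | intermediate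
19 | 3,4'-di-O-benzoyl-6,8-diprenylkaempferol | O=C(Oc1ccc(cc1)-c1oc2c(CC=C(C)C)c(O)c(CC=C(C)C)c(O)c2c(=O)c1OC(=O)c1ccccc1)c1ccccc1 | intermediate
20 | 6,8-diprenylkaempferol | CC(C)=CCc1c(O)c(CC=C(C)C)c2oc(-c3ccc(O)cc3)c(O)c(=O)c2c1O | target

Total step count: 9. Longest linear sequence: 6 (steps 1, 2, 3, 4, 8, 9). The ester arm (steps 5–7) runs in parallel.

Steps most likely to fail

1. Step 8. The processes at risk are:
 - thermal ring closure of the ortho-prenylphenol units onto their alkenes;
 - stalling at the reversible O-acylation stage;
 - hydrolysis with decarboxylation of the keto ester by the water released.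

 The fallback builds the same ring C by low-temperature anionic acylations while ring A is still protected. It sets out from 7 and comes back to the route at 20.
 - The last ring C–H of 7, again between two OMOM groups, is lithiated with n-BuLi in THF to give 2,4,6-tris(methoxymethoxy)-3,5-diprenylphenyllithium F1.
 - F1 is added at −78 °C to commercial (tert-butyldimethylsilyloxy)acetaldehyde to give the benzylic alcohol 2-(tert-butyldimethylsilyloxy)-1-[2,4,6-tris(methoxymethoxy)-3,5-diprenylphenyl]ethanol F2.
 - Oxidation with Dess–Martin periodinane buffered by NaHCO3 gives the ketone 2-(tert-butyldimethylsilyloxy)-1-[2,4,6-tris(methoxymethoxy)-3,5-diprenylphenyl]ethanone F3.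
 - The lithium enolate of F3 (LiN(SiMe3)2, 2.2 equiv, THF, −78 °C) is C-acylated by commercial 4-acetoxybenzoyl chloride to the diketone 3-(4-acetoxyphenyl)-2-(tert-butyldimethylsilyloxy)-1-[2,4,6-tris(methoxymethoxy)-3,5-diprenylphenyl]propane-1,3-dione F4.
 - About 1 M HCl in MeOH at 40 °C removes the acetal, silyl and acetyl groups and cyclodehydrates directly to 20.

 Dilute acid is acceptable at that stage because ring A is then deactivated by the acyl group and has no free carbon. This is the usual situation in MOM removals on prenylated flavonoids.

2. Step 4. The processes at risk are: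
 - incomplete cleavage of the acetals crowded by the prenyl groups;
 - electrophilic capture of the released CH2OMe unit by the open ring carbon;
 - air oxidation of the electron-rich triol during work-up.

 The fallback uses no protecting group at all. It sets out from 1 (with 3) and comes back to the route at 9. Phloroglucinol is C-alkylated with two equivalents of prenyl bromide in degassed aqueous KOH at 0 °C, where hydrogen bonding to the phenoxide oxygens steers the ambident anion to carbon. The under- and over-alkylated congeners are then removed by chromatography under argon. Selectivity is poorer, but no acetal, no acid and no formaldehyde source is involved. This fallback makes no compound outside the list (F0).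

3. Step 3. The processes at risk are competing deprotonation at the benzylic–allylic CH2 of the first prenyl group and allylic transposition during the alkylation.

 The fallback installs both prenyl groups by cross-coupling instead of deprotonation. It sets out from 2 and comes back to the route at 7, so it also replaces step 2.
 - NBS (2.0 equiv) in MeCN at 0 °C gives 2,4-dibromo-1,3,5-tris(methoxymethoxy)benzene F5.
 - A double Stille coupling of F5 with commercial Bu3SnCH2CH=CMe2 (Pd2(dba)3/P(t-Bu)3, DMF, 90 °C) transfers the linear prenyl group to both carbons.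

Further compounds
F1 | step 8 | 2,4,6-tris(methoxymethoxy)-3,5-diprenylphenyllithium | [Li]c1c(OCOC)c(CC=C(C)C)c(OCOC)c(CC=C(C)C)c1OCOC
F2 | step 8 | 2-(tert-butyldimethylsilyloxy)-1-[2,4,6-tris(methoxymethoxy)-3,5-diprenylphenyl]ethanol (racemic) | CC(C)(C)[Si](C)(C)OCC(O)c1c(OCOC)c(CC=C(C)C)c(OCOC)c(CC=C(C)C)c1OCOC
F3 | step 8 | 2-(tert-butyldimethylsilyloxy)-1-[2,4,6-tris(methoxymethoxy)-3,5-diprenylphenyl]ethanone | CC(C)(C)[Si](C)(C)OCC(=O)c1c(OCOC)c(CC=C(C)C)c(OCOC)c(CC=C(C)C)c1OCOC
F4 | step 8 | 3-(4-acetoxyphenyl)-2-(tert-butyldimethylsilyloxy)-1-[2,4,6-tris(methoxymethoxy)-3,5-diprenylphenyl]propane-1,3-dione (racemic, labile) | CC(=O)Oc1ccc(cc1)C(=O)C(O[Si](C)(C)C(C)(C)C)C(=O)c1c(OCOC)c(CC=C(C)C)c(OCOC)c(CC=C(C)C)c1OCOC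
F0 | step 4 | none | none
F5 | step 3 | 2,4-dibromo-1,3,5-tris(methoxymethoxy)benzene | COCOc1cc(OCOC)c(Br)c(OCOC)c1Br
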